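**Retrosynthetic overview**

1. End game: the eight phenols are unveiled by hydrogenolysis; the C4' carbinol comes from SN1 hydration of a 4'-methyl ether (water enters trans to the 3'-hydroxyl); the upper C3 is inverted to the all-cis array by oxidation and L-Selectride reduction.
2. Key disconnection: the pyran ring C of the lower unit, opened at O1'–C2' and C3'–C4', by a three-component, chiral-acid-controlled inverse-electron-demand oxa-[4+2] reaction of a salicylaldehyde, trimethyl orthoformate and a (Z)-β-acetoxystyrene.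
3. Enabling feature: ring A of the lower unit carries the ether oxygen O1' (on C8a') and the carbinol carbon C4' (on C4a') on adjacent ring carbons. This is a masked salicylaldehyde, hence a latent o-quinone methide O1'=C8a'–C4a'=C4', and C2'–C3' is a two-carbon unit polarised by the catechol ring on C2'.
4. The salicylaldehyde comes from Friedel–Crafts union of the C4 cation of benzylated (−)-catechin with 3,5-bis(benzyloxy)phenol (bond C4–C8'), then ortho-formylation next to the only free phenol, which fixes the 4→8 connectivity.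
5. Ring order: rings A, C and B of the upper unit come from the chiral pool; ring A of the lower unit is attached next; ring C of the lower unit is closed last, bringing its ring B with it.

Key step: step 7

Remark: unprimed locants refer to the upper unit (2S,3S,4R, all-cis), primed locants to the lower unit (2'R,3'R,4'S, 2,3-cis-3,4-trans).
Assumption: the phosphoric acid is used as the antipode that gives the 2'R series in step 7; the sense of induction is not assigned in advance.

**Route**

Step 1
Reactants: 1 (−)-catechin, (2S,3R)-2-(3,4-dihydroxyphenyl)chroman-3,5,7-triol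
Product: 2 5,7,3',4'-tetra-O-benzyl-(−)-catechin
Conditions: BnBr (4.2 equiv), K2CO3, DMF, 0 °C to rt
Reagents that add atoms: benzyl bromide, BrCc1ccccc1
Why: Williamson ether synthesis in which carbonate deprotonates only the four phenols, so the secondary alcohol and both stereocentres are left untouched.

Step 2
Reactants: 2 5,7,3',4'-tetra-O-benzyl-(−)-catechin
Product: 3 4-(2-ethoxyethoxy) ether of 2 (2S,3R,4R)
Conditions: DDQ (2 equiv), EtOCH2CH2OH (5 equiv), CH2Cl2, rt
Reagents that add atoms: 2-ethoxyethanol, CCOCCO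
Why: DDQ-mediated benzylic C–H oxidation: hydride abstraction at C4 gives the flavan-4-yl cation stabilised by the 5,7-dialkoxy ring A, which the alcohol traps (expected trans to the 2-aryl group, 4R), the configuration of this centre being immaterial because it is ionised again in step 3.

Step 3
Reactants: 3 4-(2-ethoxyethoxy) ether; 4 3,5-bis(benzyloxy)phenol (3 equiv)
Product: 5 (2S,3R,4S)-5,7-bis(benzyloxy)-2-[3,4-bis(benzyloxy)phenyl]-4-[2,4-bis(benzyloxy)-6-hydroxyphenyl]chroman-3-ol
Conditions: TMSOTf (0.3 equiv), CH2Cl2, −78 to −40 °C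
Reagents that add atoms: none
Why: Lewis-acid-promoted Friedel–Crafts alkylation (the standard proanthocyanidin interflavan coupling): the regenerated C4 cation is attacked by the phenol, used in excess to suppress self-condensation, at a carbon ortho to its free hydroxyl (two equivalent sites, each flanked by OH rather than by two benzyloxy groups) and on the face anti to the 3-hydroxyl, which sets C4 (S, 3,4-trans, 2,4-cis).

Step 4
Reactants: 5 phenol adduct
Product: 6 4,6-bis(benzyloxy)-3-{(2S,3R,4S)-5,7-bis(benzyloxy)-2-[3,4-bis(benzyloxy)phenyl]-3-hydroxychroman-4-yl}-2-hydroxybenzaldehyde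
Conditions: MgCl2, Et3N, (CH2O)n, MeCN, reflux; aqueous HCl work-up
Reagents that add atoms: formaldehyde (from paraformaldehyde), C=O
Why: Casnati–Skattebøl magnesium-mediated ortho-formylation: formaldehyde is delivered within the magnesium phenoxide to the only free position ortho to the phenol and the benzylic alkoxide is oxidised by a second formaldehyde, so the benzyl-etherified rings stay untouched and the formyl group ends up next to the oxygen that will become O1', which fixes the 4→8 connectivity.

Step 5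
Reactants: 7 3,4-bis(benzyloxy)benzaldehyde
Product: 8 1,2-bis(benzyloxy)-4-ethynylbenzene
Conditions: dimethyl (1-diazo-2-oxopropyl)phosphonate, K2CO3, MeOH/THF, rt
Reagents that add atoms: dimethyl (1-diazo-2-oxopropyl)phosphonate, CC(=O)C(=[N+]=[N-])P(=O)(OC)OC
Why: Ohira–Bestmann (Seyferth–Gilbert) homologation: the diazomethylphosphonate anion formed by methanolysis adds to the aldehyde and the resulting alkylidene carbene rearranges to the terminal alkyne under conditions that spare benzyl ethers.

Step 6
Reactants: 8 1,2-bis(benzyloxy)-4-ethynylbenzene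
Product: 9 (Z)-2-[3,4-bis(benzyloxy)phenyl]ethenyl acetate
Conditions: AcOH (1.3 equiv), [RuCl2(p-cymene)]2 (1 mol %), P(4-ClC6H4)3 (3 mol %), DMAP (4 mol %), toluene, 60 °C
Reagents that add atoms: acetic acid, CC(=O)O
Why: Ruthenium-catalysed anti-Markovnikov hydro-acyloxylation of a terminal alkyne: acetate adds to the ruthenium vinylidene and protonolysis delivers the Z-enol ester stereoselectively.

Step 7
Reactants: 6 salicylaldehyde; 9 (Z)-enol acetate (2 equiv)
Product: 12 protected dimer: octa-O-benzyl 3'-O-acetyl-4'-O-methyl cycloadduct (upper unit 2S,3R,4R; lower unit 2'R,3'R,4'S), via dimethyl acetal 10 (not isolated), via methoxy-o-quinone methide 11 (not isolated)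
Conditions: HC(OMe)3 (3 equiv), TRIP [3,3'-bis(2,4,6-triisopropylphenyl)-1,1'-binaphthyl-2,2'-diyl hydrogen phosphate] (10 mol %, whichever enantiomer delivers (2'R)-12), 4 Å MS, toluene, −20 °C to rt; aqueous NaHCO3 work-up
Reagents that add atoms: trimethyl orthoformate, COC(OC)OC
Why: Proposed new method: under the chiral phosphoric acid the orthoformate converts the aldehyde into dimethyl acetal 10, which loses methanol with help from the free ortho-hydroxyl to give the α-methoxy-o-quinone methide 11 (its protonated form is the phosphate-paired oxocarbenium ion), an electron-poor oxa-diene O1'=C8a'–C4a'=C4' that is captured by the electron-rich enol acetate 9 in an inverse-electron-demand oxa-[4+2] cycloaddition; the closest known reactions are the acid-catalysed three-component coupling of salicylaldehydes, trimethyl orthoformate and styrenes or enol ethers to 4-alkoxychromans and the chiral-phosphoric-acid-controlled [4+2] cycloadditions of o-quinone methides with styrenes, the new element being a β-acyloxystyrene as the 2π partner. The one ring that is closed, pyran ring C of the lower unit, is formed by a concerted but asynchronous [4+2] closure in which C4'–C3' bonding runs ahead of O1'–C2' bonding (in the stepwise limit a 6-endo closure of the phenol oxygen onto the benzylic cation). Regiochemistry should follow from the 4-benzyloxyphenyl group, which stabilises positive charge at C2' far better than the acetoxy group does at C3', so that the acetoxy-bearing carbon bonds to C4' and the benzylic carbon to O1'; because only one phenolic hydroxyl is free, the ring can only close to the 4→8 linked isomer. C3' is set relative to C2' by suprafacial transfer of the Z geometry of 9 (2',3'-cis); C4' is set by endo approach of the aryl and acetoxy groups to a heterodiene whose methoxy group lies inside (3',4'-trans, the epimer that reversible ionisation at C4' in the presence of methanol also favours, and a centre that step 11 sets again in any case); the absolute configuration at C2' (R) is set by the chiral phosphate, which is hydrogen-bonded to the quinone methide oxygen and shields one face of the diene. The step therefore needs facial selectivity from the catalyst against whatever bias the resident upper unit at C8' exerts, and retention of the alkene geometry; low temperature, a non-polar solvent and the tight ion pair are chosen to keep the addition concerted, and C2' epimers would be diastereomers separable by chromatography.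

Step 8
Reactants: 12 protected dimer with free upper 3-hydroxyl
Product: 13 upper flavan-3-one (upper unit 2S,4R; lower unit unchanged)
Conditions: Dess–Martin periodinane (1.5 equiv), CH2Cl2, rt
Reagents that add atoms: none
Why: Dess–Martin oxidation of the only free hydroxyl (the lower 3'-oxygen is acetylated) under neutral conditions gives the flavan-3-one without touching the acid-labile 4'-methyl ether or epimerising C2 and C4, whose cis-diequatorial arrangement is in any case the thermodynamic one.

Step 9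
Reactants: 13 upper flavan-3-one
Product: 14 all-cis upper alcohol (upper unit 2S,3S,4R; lower unit 3'-O-acetyl-4'-O-methyl)
Conditions: LiBH(s-Bu)3 (L-Selectride, 1.5 equiv), THF, −78 °C; then H2O
Reagents that add atoms: none
Why: Diastereoselective ketone reduction: the bulky L-Selectride attacks the half-chair from the equatorial direction, on the face opposite the two flanking pseudo-equatorial aryl groups, as in its reduction of benzylated flavan-3-ones to epicatechins and of cis-2,6-disubstituted cyclohexanones, giving the axial 3-hydroxyl cis to both neighbours (3S, all-cis) while the acetate survives at −78 °C.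

Step 10
Reactants: 14 all-cis upper alcohol with lower 3'-acetate
Product: 15 octa-O-benzyl 3,3'-diol 4'-methyl ether
Conditions: K2CO3 (0.2 equiv), MeOH/THF, 0 °C to rt
Reagents that add atoms: none
Why: Base-catalysed transesterification (Zemplén-type methanolysis) removes the acetate without affecting benzyl ethers, the benzylic methyl ether or any stereocentre.

Step 11
Reactants: 15 octa-O-benzyl 3,3'-diol 4'-methyl ether
Product: 16 octa-O-benzyl 3,3',4'-triol (lower unit 2'R,3'R,4'S)
Conditions: TsOH·H2O (10 mol %), THF/H2O (4:1), 5 mM, rt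
Reagents that add atoms: water, O
Why: SN1 solvolysis of the activated benzylic ether: the 5',7'-dialkoxy-stabilised C4' cation is captured by water from the face anti to the axial 3'-hydroxyl and the 2'-aryl group, the invariable course of C4 substitution in 2,3-cis flavans, which sets C4' (S, 3',4'-trans) whatever the epimer composition of the methyl ether.

Step 12
Reactants: 16 octa-O-benzyl 3,3',4'-triol
Product: 17 target, (2R,3R,4S)-2-(3,4-dihydroxyphenyl)-8-[(2S,3S,4R)-2-(3,4-dihydroxyphenyl)-3,5,7-trihydroxychroman-4-yl]chroman-3,4,5,7-tetrol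
Conditions: H2 (1 atm), Pd(OH)2/C, THF/MeOH/H2O, rt, short reaction time
Reagents that add atoms: none
Why: Catalytic hydrogenolysis of the eight aryl benzyl ethers under neutral conditions (the standard last step of procyanidin syntheses), under which aryl benzyl ethers should cleave much faster than the secondary benzylic C2–O, C2'–O and C4'–O bonds, no stereocentre being affected.

**Compound list**

1 | (−)-catechin, (2S,3R)-2-(3,4-dihydroxyphenyl)chroman-3,5,7-triol | Oc1cc(O)c2c(c1)O[C@@H](c1ccc(O)c(O)c1)[C@H](O)C2 | starting material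
2 | (2S,3R)-5,7-bis(benzyloxy)-2-[3,4-bis(benzyloxy)phenyl]chroman-3-ol (tetra-O-benzyl-(−)-catechin) | O(Cc1ccccc1)c1cc(OCc3ccccc3)c2c(c1)O[C@@H](c1ccc(OCc3ccccc3)c(OCc3ccccc3)c1)[C@H](O)C2 | intermediate
3 | (2S,3R,4R)-5,7-bis(benzyloxy)-2-[3,4-bis(benzyloxy)phenyl]-4-(2-ethoxyethoxy)chroman-3-ol | O(Cc1ccccc1)c1cc(OCc3ccccc3)c2c(c1)O[C@@H](c1ccc(OCc3ccccc3)c(OCc3ccccc3)c1)[C@H](O)[C@@H]2OCCOCC | intermediate
4 | 3,5-bis(benzyloxy)phenol | Oc1cc(OCc2ccccc2)cc(OCc2ccccc2)c1 | starting material
5 | (2S,3R,4S)-5,7-bis(benzyloxy)-2-[3,4-bis(benzyloxy)phenyl]-4-[2,4-bis(benzyloxy)-6-hydroxyphenyl]chroman-3-ol | O(Cc1ccccc1)c1cc(OCc3ccccc3)c2c(c1)O[C@@H](c1ccc(OCc3ccccc3)c(OCc3ccccc3)c1)[C@H](O)[C@H]2c1c(O)cc(OCc2ccccc2)cc1OCc1ccccc1 | intermediate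
6 | 4,6-bis(benzyloxy)-3-{(2S,3R,4S)-5,7-bis(benzyloxy)-2-[3,4-bis(benzyloxy)phenyl]-3-hydroxychroman-4-yl}-2-hydroxybenzaldehyde | O(Cc1ccccc1)c1cc(OCc3ccccc3)c2c(c1)O[C@@H](c1ccc(OCc3ccccc3)c(OCc3ccccc3)c1)[C@H](O)[C@H]2c1c(O)c(C=O)c(OCc2ccccc2)cc1OCc1ccccc1 | intermediate
7 | 3,4-bis(benzyloxy)benzaldehyde | O=Cc1ccc(OCc2ccccc2)c(OCc2ccccc2)c1 | starting material
8 | 1,2-bis(benzyloxy)-4-ethynylbenzene | C#Cc1ccc(OCc2ccccc2)c(OCc2ccccc2)c1 | intermediate
9 | (Z)-2-[3,4-bis(benzyloxy)phenyl]ethenyl acetate | CC(=O)O/C=C\c1ccc(OCc2ccccc2)c(OCc2ccccc2)c1 | intermediate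
10 | dimethyl acetal of 6 (configuration as in 6), not isolated | O(Cc1ccccc1)c1cc(OCc3ccccc3)c2c(c1)O[C@@H](c1ccc(OCc3ccccc3)c(OCc3ccccc3)c1)[C@H](O)[C@H]2c1c(O)c(C(OC)OC)c(OCc2ccccc2)cc1OCc1ccccc1 | intermediate
11 | α-methoxy-o-quinone methide from 10: 3,5-bis(benzyloxy)-2-(flavan-4-yl)-6-[(Z)-methoxymethylidene]cyclohexa-2,4-dien-1-one, methoxy group syn to the ring carbonyl, upper unit as in 6, not isolated | O(Cc1ccccc1)c1cc(OCc3ccccc3)c2c(c1)O[C@@H](c1ccc(OCc3ccccc3)c(OCc3ccccc3)c1)[C@H](O)[C@H]2C1=C(OCc2ccccc2)C=C(OCc2ccccc2)/C(=C/OC)C1=O | intermediate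
12 | (2R,3R,4S)-5,7-bis(benzyloxy)-2-[3,4-bis(benzyloxy)phenyl]-8-{(2S,3R,4R)-5,7-bis(benzyloxy)-2-[3,4-bis(benzyloxy)phenyl]-3-hydroxychroman-4-yl}-4-methoxychroman-3-yl acetate | O(Cc1ccccc1)c1cc(OCc3ccccc3)c2c(c1)O[C@@H](c1ccc(OCc3ccccc3)c(OCc3ccccc3)c1)[C@H](O)[C@H]2c1c(OCc2ccccc2)cc(OCc2ccccc2)c2c1O[C@H](c1ccc(OCc3ccccc3)c(OCc3ccccc3)c1)[C@H](OC(C)=O)[C@H]2OC | intermediate
13 | (2R,3R,4S)-5,7-bis(benzyloxy)-2-[3,4-bis(benzyloxy)phenyl]-8-{(2S,4R)-5,7-bis(benzyloxy)-2-[3,4-bis(benzyloxy)phenyl]-3-oxochroman-4-yl}-4-methoxychroman-3-yl acetate | O(Cc1ccccc1)c1cc(OCc3ccccc3)c2c(c1)O[C@@H](c1ccc(OCc3ccccc3)c(OCc3ccccc3)c1)C(=O)[C@H]2c1c(OCc2ccccc2)cc(OCc2ccccc2)c2c1O[C@H](c1ccc(OCc3ccccc3)c(OCc3ccccc3)c1)[C@H](OC(C)=O)[C@H]2OC | intermediate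
14 | (2R,3R,4S)-5,7-bis(benzyloxy)-2-[3,4-bis(benzyloxy)phenyl]-8-{(2S,3S,4R)-5,7-bis(benzyloxy)-2-[3,4-bis(benzyloxy)phenyl]-3-hydroxychroman-4-yl}-4-methoxychroman-3-yl acetate | O(Cc1ccccc1)c1cc(OCc3ccccc3)c2c(c1)O[C@@H](c1ccc(OCc3ccccc3)c(OCc3ccccc3)c1)[C@@H](O)[C@H]2c1c(OCc2ccccc2)cc(OCc2ccccc2)c2c1O[C@H](c1ccc(OCc3ccccc3)c(OCc3ccccc3)c1)[C@H](OC(C)=O)[C@H]2OC | intermediate
15 | (2R,3R,4S)-5,7-bis(benzyloxy)-2-[3,4-bis(benzyloxy)phenyl]-8-{(2S,3S,4R)-5,7-bis(benzyloxy)-2-[3,4-bis(benzyloxy)phenyl]-3-hydroxychroman-4-yl}-4-methoxychroman-3-ol | O(Cc1ccccc1)c1cc(OCc3ccccc3)c2c(c1)O[C@@H](c1ccc(OCc3ccccc3)c(OCc3ccccc3)c1)[C@@H](O)[C@H]2c1c(OCc2ccccc2)cc(OCc2ccccc2)c2c1O[C@H](c1ccc(OCc3ccccc3)c(OCc3ccccc3)c1)[C@H](O)[C@H]2OC | intermediate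
16 | (2R,3R,4S)-5,7-bis(benzyloxy)-2-[3,4-bis(benzyloxy)phenyl]-8-{(2S,3S,4R)-5,7-bis(benzyloxy)-2-[3,4-bis(benzyloxy)phenyl]-3-hydroxychroman-4-yl}chroman-3,4-diol | O(Cc1ccccc1)c1cc(OCc3ccccc3)c2c(c1)O[C@@H](c1ccc(OCc3ccccc3)c(OCc3ccccc3)c1)[C@@H](O)[C@H]2c1c(OCc2ccccc2)cc(OCc2ccccc2)c2c1O[C@H](c1ccc(OCc3ccccc3)c(OCc3ccccc3)c1)[C@H](O)[C@H]2O | intermediate
17 | (2R,3R,4S)-2-(3,4-dihydroxyphenyl)-8-[(2S,3S,4R)-2-(3,4-dihydroxyphenyl)-3,5,7-trihydroxychroman-4-yl]chroman-3,4,5,7-tetrol (CNP0114173.1) | Oc1cc(O)c2c(c1)O[C@@H](c1ccc(O)c(O)c1)[C@@H](O)[C@H]2c1c(O)cc(O)c2c1O[C@H](c1ccc(O)c(O)c1)[C@H](O)[C@H]2O | target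

**Step count and risks**

Total step count: 12. Longest linear sequence: 10 steps (steps 1–4 and 7–12, from (−)-catechin); the dienophile branch (steps 5–6) is two steps.

Steps most likely to fail, and fallbacks:

Step 7 (proposed new method). The cycloaddition may leave the concerted pathway, so that the benzylic cation rotates before ring closure and the Z geometry is lost (2',3'-trans material). The facial selectivity at C2' may be poor or opposed by the upper unit. The enol acetate may bond through its other terminus, or the oxocarbenium ion may be consumed by transacetalisation and arene alkylation instead of cycloaddition. The fallback gives up de novo closure of the lower pyran ring and uses only known flavanol chemistry; it sets out from 3 and returns at 15. Commercial (−)-epicatechin is perbenzylated (BnBr, K2CO3, DMF) to 5,7,3',4'-tetra-O-benzyl-(−)-epicatechin F1. TMSOTf-promoted Friedel–Crafts coupling of 3 with an excess of F1 in CH2Cl2 at −78 °C should give the 4→8 linked octa-O-benzyl ent-catechin–epicatechin diol F2 (upper unit 3,4-trans). Dess–Martin oxidation of both hydroxyls gives the 3,3'-dione F3, and L-Selectride reduction of both ketones, each from the face opposite its 2-aryl group, gives the diol F4 (upper unit all-cis, lower unit 2,3-cis). DDQ in CH2Cl2/MeOH then oxidises the only benzylic methylene (C4'), and methanol adds trans to the 3'-hydroxyl to give 15, from which steps 11 and 12 follow.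

Step 3. The flavanyl cation may attack phenol 4 para to the hydroxyl (between the two benzyloxy groups), which would lead into the 4→6 series; it may also alkylate on oxygen, add with poor 3,4-trans selectivity, or be lost to self-condensation of 3. The fallback uses a symmetrical nucleophile so that no regiochemical choice arises at the C–C bond-forming stage; it sets out from 3 and returns at 6. Coupling of 3 with excess phloroglucinol (BF3·OEt2, THF/CH2Cl2, low temperature) gives the (2S,3R,4S)-4-(2,4,6-trihydroxyphenyl) adduct F5 as a single regioisomer by symmetry. Vilsmeier–Haack formylation (POCl3, DMF, then water) takes place on the free phloroglucinol ring, far more nucleophilic than the benzylated rings, and gives the trihydroxybenzaldehyde F6. Benzylation with two equivalents of BnBr and K2CO3 in DMF etherifies the hydroxyl para to the formyl group and the less hindered of the two chelated hydroxyls, leaving the hydroxyl flanked by the flavanyl and formyl groups free, which is 6.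

Step 12. The doubly activated, unprotected C4' carbinol may be cleaved reductively on palladium, or ionise and condense with the liberated phloroglucinol rings at the catalyst surface. The fallback reverses the order of the last two operations so that C4' is still capped as its methyl ether during hydrogenolysis; it sets out from 15 and returns at 17. Hydrogenolysis of 15 (H2, Pd(OH)2/C, THF/MeOH) gives the free-phenolic 4'-O-methyl ether F7, and exchange of methoxy for hydroxy in dilute aqueous acid at high dilution (the solvolysis that the free 5',7'-dihydroxy ring makes easy, with water entering trans to the 3'-hydroxyl) gives 17.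

Further compounds
F1 | step 7 | (2R,3R)-5,7-bis(benzyloxy)-2-[3,4-bis(benzyloxy)phenyl]chroman-3-ol (tetra-O-benzyl-(−)-epicatechin) | O(Cc1ccccc1)c1cc(OCc3ccccc3)c2c(c1)O[C@H](c1ccc(OCc3ccccc3)c(OCc3ccccc3)c1)[C@H](O)C2
F2 | step 7 | (2R,3R)-5,7-bis(benzyloxy)-2-[3,4-bis(benzyloxy)phenyl]-8-{(2S,3R,4R)-5,7-bis(benzyloxy)-2-[3,4-bis(benzyloxy)phenyl]-3-hydroxychroman-4-yl}chroman-3-ol | O(Cc1ccccc1)c1cc(OCc3ccccc3)c2c(c1)O[C@@H](c1ccc(OCc3ccccc3)c(OCc3ccccc3)c1)[C@H](O)[C@H]2c1c(OCc2ccccc2)cc(OCc2ccccc2)c2c1O[C@H](c1ccc(OCc3ccccc3)c(OCc3ccccc3)c1)[C@H](O)C2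
F3 | step 7 | (2R)-5,7-bis(benzyloxy)-2-[3,4-bis(benzyloxy)phenyl]-8-{(2S,4R)-5,7-bis(benzyloxy)-2-[3,4-bis(benzyloxy)phenyl]-3-oxochroman-4-yl}chroman-3-one | O(Cc1ccccc1)c1cc(OCc3ccccc3)c2c(c1)O[C@@H](c1ccc(OCc3ccccc3)c(OCc3ccccc3)c1)C(=O)[C@H]2c1c(OCc2ccccc2)cc(OCc2ccccc2)c2c1O[C@H](c1ccc(OCc3ccccc3)c(OCc3ccccc3)c1)C(=O)C2
F4 | step 7 | (2R,3R)-5,7-bis(benzyloxy)-2-[3,4-bis(benzyloxy)phenyl]-8-{(2S,3S,4R)-5,7-bis(benzyloxy)-2-[3,4-bis(benzyloxy)phenyl]-3-hydroxychroman-4-yl}chroman-3-ol | O(Cc1ccccc1)c1cc(OCc3ccccc3)c2c(c1)O[C@@H](c1ccc(OCc3ccccc3)c(OCc3ccccc3)c1)[C@@H](O)[C@H]2c1c(OCc2ccccc2)cc(OCc2ccccc2)c2c1O[C@H](c1ccc(OCc3ccccc3)c(OCc3ccccc3)c1)[C@H](O)C2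
F5 | step 3 | (2S,3R,4S)-5,7-bis(benzyloxy)-2-[3,4-bis(benzyloxy)phenyl]-4-(2,4,6-trihydroxyphenyl)chroman-3-ol | O(Cc1ccccc1)c1cc(OCc3ccccc3)c2c(c1)O[C@@H](c1ccc(OCc3ccccc3)c(OCc3ccccc3)c1)[C@H](O)[C@H]2c1c(O)cc(O)cc1O
F6 | step 3 | 3-{(2S,3R,4S)-5,7-bis(benzyloxy)-2-[3,4-bis(benzyloxy)phenyl]-3-hydroxychroman-4-yl}-2,4,6-trihydroxybenzaldehyde | O(Cc1ccccc1)c1cc(OCc3ccccc3)c2c(c1)O[C@@H](c1ccc(OCc3ccccc3)c(OCc3ccccc3)c1)[C@H](O)[C@H]2c1c(O)cc(O)c(C=O)c1O
F7 | step 12 | (2R,3R,4S)-2-(3,4-dihydroxyphenyl)-8-[(2S,3S,4R)-2-(3,4-dihydroxyphenyl)-3,5,7-trihydroxychroman-4-yl]-4-methoxychroman-3,5,7-triol | Oc1cc(O)c2c(c1)O[C@@H](c1ccc(O)c(O)c1)[C@@H](O)[C@H]2c1c(O)cc(O)c2c1O[C@H](c1ccc(O)c(O)c1)[C@H](O)[C@H]2OC
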